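**Retrosynthetic overview**
- Target 14 comes from 13 by desilylation, 13 from cis-alcohol 12 by oxidation at C4, and 12 from isoflavone 10 by asymmetric transfer hydrogenation with dynamic kinetic resolution, which sets C3. Isoflavone 10 comes from dibromoisoflavone 7 by a protecting-group change and a two-fold prenylation at C6 and C3'.
- Dibromoisoflavone 7 comes from trans-2'-fluorochalcone epoxide 5 in one flask. Oxirane strain release drives a 1,2-aroyl shift that makes C3–C4. The former oxirane oxygen, now the enolate oxygen on C2, then displaces fluoride at C8a and makes O1–C8a.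
- Enabling feature: the C4 carbonyl of ring C sits on C4a of ring A, ortho to C8a. The same acyl group is therefore both a good migrating group and the activator for substitution at C8a. The 4'-oxygen of ring B, para to C1', stabilises positive charge at C3, so the oxirane opens only at that carbon.
- Epoxide 5 comes from chalcone 4, and 4 from 2 and 3 by Claisen–Schmidt condensation. The linear chalcone skeleton becomes the branched isoflavonoid skeleton by a 1,2-shift, as in the biosynthesis, except that there ring B migrates and here the aroyl group does.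
- Ring order: rings A and B are bought as arenes. Ring C is the only ring formed (step 4).

Key step: step 4

Remark on the chemistry: the stereocentre in the SMILES is C3 and reads as S (ranking C4 > C2 > C1' > H). It is benzylic and α to the C4 ketone, hence labile to base, so it is created late and sees only non-basic conditions afterwards.

**Step 1**
Reactants: 1 2-bromo-5-fluoroanisole
Product: 2 1-(5-bromo-2-fluoro-4-methoxyphenyl)ethan-1-one
Conditions: AcCl, AlCl3, CH2Cl2, 0 °C to rt
Reagents that add atoms: acetyl chloride, CC(=O)Cl
Why: Friedel–Crafts acylation in which methoxy (para) and fluorine (ortho) direct to the same carbon, while the only other activated site is crowded between OMe and F, so one regioisomer with F ortho and OMe para to the acetyl group is expected.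

**Step 2**
Reactants: 2 1-(5-bromo-2-fluoro-4-methoxyphenyl)ethan-1-one, 3 3-bromo-4-methoxybenzaldehyde
Product: 4 (E)-3-(3-bromo-4-methoxyphenyl)-1-(5-bromo-2-fluoro-4-methoxyphenyl)prop-2-en-1-one
Conditions: KOH (aq), EtOH, 0 °C to rt
Reagents that add atoms: none
Why: Claisen–Schmidt condensation (aldol addition, then E1cB loss of water) between the only enolisable partner 2 and the non-enolisable aldehyde 3 should give the conjugated E-enone, and the aryl fluoride should not be displaced at or below room temperature.

**Step 3**
Reactants: 4 (E)-3-(3-bromo-4-methoxyphenyl)-1-(5-bromo-2-fluoro-4-methoxyphenyl)prop-2-en-1-one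
Product: 5 rac-trans-(5-bromo-2-fluoro-4-methoxyphenyl)[(2R*,3S*)-3-(3-bromo-4-methoxyphenyl)oxiran-2-yl]methanone
Conditions: 30% H2O2, NaOH (aq), MeOH–THF, 0 °C to rt
Reagents that add atoms: hydrogen peroxide, OO
Why: Weitz–Scheffer nucleophilic epoxidation (conjugate addition of hydroperoxide, then enolate closure on the O–O bond) should give the racemic trans-epoxide, and no absolute control is needed because both oxirane stereocentres are erased in step 4.

**Step 4**
Reactants: 5 rac-trans-(5-bromo-2-fluoro-4-methoxyphenyl)[(2R*,3S*)-3-(3-bromo-4-methoxyphenyl)oxiran-2-yl]methanone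
Product: 7 6-bromo-3-(3-bromo-4-methoxyphenyl)-7-methoxy-4H-chromen-4-one, via ketoaldehyde 6 (not isolated)
Conditions: BF3·OEt2 (0.2 equiv), toluene, 0 °C, 15 min; then K2CO3 (3 equiv), DMF, same flask, 80 °C
Reagents that add atoms: none
Why: BF3 binds the oxirane oxygen of 5 and the C–O bond at the carbon bearing ring B (future C3) ionises, since the para methoxy group of ring B stabilises charge there whereas the other oxirane carbon is α to the carbonyl; relief of ring strain then drives a 1,2-shift of the aroyl group from the future C2 to C3 (C3–C4 bond) and turns the oxirane oxygen into the formyl, largely enol, oxygen of 6. Added K2CO3 converts 6 into its enolate, whose oxygen adds to the fluorine-bearing carbon ortho to the ketone and expels fluoride by way of a Meisenheimer adduct (O1–C8a bond). The closest known reaction types are the Lewis-acid House–Meinwald acyl migration of chalcone epoxides to α-formyl deoxybenzoins and the carbonate-mediated intramolecular SNAr of 1-(2-halophenyl)-1,3-dicarbonyl compounds to chromones, which are merely run in one flask here. Ring C is the only ring closed, by a six-membered intramolecular addition–elimination at an aromatic sp2 carbon from the enolate rotamer that holds the oxygen and the aroyl group cis on C2=C3. No stereocentre is created, because C3 ends sp2 in the 4-pyranone, so racemic 5 suffices and C3 is set in step 8. The step needs aroyl over hydride migration, secured by the higher migratory aptitude of acyl groups in α,β-epoxy ketones, and displacement of fluoride only, secured because fluorine alone sits ortho to the carbonyl while both bromines occupy non-activated positions.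

**Step 5**
Reactants: 7 6-bromo-3-(3-bromo-4-methoxyphenyl)-7-methoxy-4H-chromen-4-one
Product: 8 6-bromo-3-(3-bromo-4-hydroxyphenyl)-7-hydroxy-4H-chromen-4-one
Conditions: BBr3, CH2Cl2, −78 °C to rt; H2O work-up
Reagents that add atoms: none
Why: Lewis-acid cleavage of aryl methyl ethers with BBr3 is standard for methoxyisoflavones and is placed before the prenyl groups are introduced, because these would not survive it.

**Step 6**
Reactants: 8 6-bromo-3-(3-bromo-4-hydroxyphenyl)-7-hydroxy-4H-chromen-4-one
Product: 9 6-bromo-3-[3-bromo-4-(tert-butyldimethylsilyloxy)phenyl]-7-(tert-butyldimethylsilyloxy)-4H-chromen-4-one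
Conditions: TBSCl, imidazole, DMF, rt
Reagents that add atoms: tert-butyldimethylsilyl chloride, CC(C)(C)[Si](C)(C)Cl
Why: Imidazole-promoted silylation masks both phenols with groups that tolerate base-free cross-coupling, transfer hydrogenation and Dess–Martin oxidation and can later be removed without base.

**Step 7**
Reactants: 9 6-bromo-3-[3-bromo-4-(tert-butyldimethylsilyloxy)phenyl]-7-(tert-butyldimethylsilyloxy)-4H-chromen-4-one
Product: 10 7-(tert-butyldimethylsilyloxy)-3-[4-(tert-butyldimethylsilyloxy)-3-(3-methylbut-2-enyl)phenyl]-6-(3-methylbut-2-enyl)-4H-chromen-4-one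
Conditions: Bu3SnCH2CH=CMe2 (2.5 equiv), Pd(PPh3)4 (10 mol %), toluene, 105 °C
Reagents that add atoms: tributyl(3-methylbut-2-en-1-yl)stannane, CCCC[Sn](CCCC)(CCCC)CC=C(C)C
Why: Two-fold Migita–Kosugi–Stille coupling (oxidative addition of zerovalent palladium into each C–Br bond, transmetalation, then reductive elimination from the less hindered σ-prenyl palladium species) should place linear prenyl groups at C6 and C3' under base-free conditions that spare the silyl ethers.

**Step 8**
Reactants: 10 7-(tert-butyldimethylsilyloxy)-3-[4-(tert-butyldimethylsilyloxy)-3-(3-methylbut-2-enyl)phenyl]-6-(3-methylbut-2-enyl)-4H-chromen-4-one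
Product: 12 (3S,4S)-7-(tert-butyldimethylsilyloxy)-3-[4-(tert-butyldimethylsilyloxy)-3-(3-methylbut-2-enyl)phenyl]-6-(3-methylbut-2-enyl)chroman-4-ol, via racemising isoflavanone 11 (not isolated)
Conditions: RuCl[(S,S)-TsDPEN](mesitylene) (3 mol %), HCO2H/Et3N (5:2), EtOAc, 40 °C
Reagents that add atoms: none
Why: Noyori–Ikariya asymmetric transfer hydrogenation run as a domino conjugate reduction and dynamic kinetic resolution, a sequence known for isoflavones, in which ruthenium hydride saturates C2=C3 to 11, 11 racemises at C3 through its enol under Et3N, and the (S,S)-catalyst reduces only the (3S)-enantiomer on the carbonyl face anti to ring B, so that C4 becomes S and C3 is fixed as S in the cis-alcohol while the isolated prenyl alkenes stay untouched.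

**Step 9**
Reactants: 12 (3S,4S)-7-(tert-butyldimethylsilyloxy)-3-[4-(tert-butyldimethylsilyloxy)-3-(3-methylbut-2-enyl)phenyl]-6-(3-methylbut-2-enyl)chroman-4-ol
Product: 13 (3S)-7-(tert-butyldimethylsilyloxy)-3-[4-(tert-butyldimethylsilyloxy)-3-(3-methylbut-2-enyl)phenyl]-6-(3-methylbut-2-enyl)chroman-4-one
Conditions: Dess–Martin periodinane, CH2Cl2, 0 °C to rt
Reagents that add atoms: none
Why: Dess–Martin oxidation of the secondary benzylic alcohol under non-basic conditions removes the auxiliary C4 stereocentre and should leave the enolisable C3 stereocentre untouched, and C3 keeps the descriptor S because the substituent ranking does not change.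

**Step 10**
Reactants: 13 (3S)-7-(tert-butyldimethylsilyloxy)-3-[4-(tert-butyldimethylsilyloxy)-3-(3-methylbut-2-enyl)phenyl]-6-(3-methylbut-2-enyl)chroman-4-one
Product: 14 (3S)-7-hydroxy-3-[4-hydroxy-3-(3-methylbut-2-enyl)phenyl]-6-(3-methylbut-2-enyl)chroman-4-one
Conditions: KHF2 (excess), MeOH–THF, rt
Reagents that add atoms: none
Why: Cleavage of phenolic silyl ethers by the mildly acidic bifluoride salt is driven by Si–F bond formation, and because the medium is neither basic nor strongly acidic, neither epimerisation at C3 nor cyclisation of the ortho-prenylphenols to chromans should intervene.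

**Compound list**
1 | 2-bromo-5-fluoroanisole | COc1cc(F)ccc1Br | starting material
2 | 1-(5-bromo-2-fluoro-4-methoxyphenyl)ethan-1-one | COc1cc(F)c(C(C)=O)cc1Br | intermediate
3 | 3-bromo-4-methoxybenzaldehyde | COc1ccc(C=O)cc1Br | starting material
4 | (E)-3-(3-bromo-4-methoxyphenyl)-1-(5-bromo-2-fluoro-4-methoxyphenyl)prop-2-en-1-one | COc1ccc(/C=C/C(=O)c2cc(Br)c(OC)cc2F)cc1Br | intermediate
5 | rac-trans-(5-bromo-2-fluoro-4-methoxyphenyl)[(2R*,3S*)-3-(3-bromo-4-methoxyphenyl)oxiran-2-yl]methanone (racemic, one enantiomer drawn) | O=C(c1cc(Br)c(OC)cc1F)[C@@H]2O[C@H]2c3ccc(OC)c(Br)c3 | intermediate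
6 | 2-(3-bromo-4-methoxyphenyl)-3-(5-bromo-2-fluoro-4-methoxyphenyl)-3-oxopropanal (largely enolised, not isolated) | O=CC(c1ccc(OC)c(Br)c1)C(=O)c2cc(Br)c(OC)cc2F | intermediate
7 | 6-bromo-3-(3-bromo-4-methoxyphenyl)-7-methoxy-4H-chromen-4-one | COc1ccc(-c2coc3cc(OC)c(Br)cc3c2=O)cc1Br | intermediate
8 | 6-bromo-3-(3-bromo-4-hydroxyphenyl)-7-hydroxy-4H-chromen-4-one | Oc1ccc(-c2coc3cc(O)c(Br)cc3c2=O)cc1Br | intermediate
9 | 6-bromo-3-[3-bromo-4-(tert-butyldimethylsilyloxy)phenyl]-7-(tert-butyldimethylsilyloxy)-4H-chromen-4-one | CC(C)(C)[Si](C)(C)Oc1ccc(-c2coc3cc(O[Si](C)(C)C(C)(C)C)c(Br)cc3c2=O)cc1Br | intermediate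
10 | 7-(tert-butyldimethylsilyloxy)-3-[4-(tert-butyldimethylsilyloxy)-3-(3-methylbut-2-enyl)phenyl]-6-(3-methylbut-2-enyl)-4H-chromen-4-one | CC(C)=CCc1cc(-c2coc3cc(O[Si](C)(C)C(C)(C)C)c(CC=C(C)C)cc3c2=O)ccc1O[Si](C)(C)C(C)(C)C | intermediate
11 | rac-7-(tert-butyldimethylsilyloxy)-3-[4-(tert-butyldimethylsilyloxy)-3-(3-methylbut-2-enyl)phenyl]-6-(3-methylbut-2-enyl)chroman-4-one (racemising at C3, not isolated) | CC(C)=CCc1cc(C2COc3cc(O[Si](C)(C)C(C)(C)C)c(CC=C(C)C)cc3C2=O)ccc1O[Si](C)(C)C(C)(C)C | intermediate
12 | (3S,4S)-7-(tert-butyldimethylsilyloxy)-3-[4-(tert-butyldimethylsilyloxy)-3-(3-methylbut-2-enyl)phenyl]-6-(3-methylbut-2-enyl)chroman-4-ol | CC(C)=CCc1cc([C@H]2COc3cc(O[Si](C)(C)C(C)(C)C)c(CC=C(C)C)cc3[C@H]2O)ccc1O[Si](C)(C)C(C)(C)C | intermediate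
13 | (3S)-7-(tert-butyldimethylsilyloxy)-3-[4-(tert-butyldimethylsilyloxy)-3-(3-methylbut-2-enyl)phenyl]-6-(3-methylbut-2-enyl)chroman-4-one | CC(C)=CCc1cc([C@H]2COc3cc(O[Si](C)(C)C(C)(C)C)c(CC=C(C)C)cc3C2=O)ccc1O[Si](C)(C)C(C)(C)C | intermediate
14 | (3S)-7-hydroxy-3-[4-hydroxy-3-(3-methylbut-2-enyl)phenyl]-6-(3-methylbut-2-enyl)chroman-4-one | CC(C)=CCc1cc([C@H]2COc3cc(O)c(CC=C(C)C)cc3C2=O)ccc1O | target

Total step count: 10
Longest linear sequence: 10 steps (1 to 14; 3 enters as bought)

**Steps most likely to fail**

Step 4. Hydride migration, or capture of the benzylic cation by fluoride, may compete with the aroyl shift. Retro-Claisen loss of the formyl group under carbonate may also outrun ring closure. The fallback sets out from chalcone 4 and moves ring B instead of the aroyl group. Oxidative 1,2-aryl migration with PhI(OH)OTs in MeOH/HC(OMe)3 should give the β-keto acetal 2-(3-bromo-4-methoxyphenyl)-1-(5-bromo-2-fluoro-4-methoxyphenyl)-3,3-dimethoxypropan-1-one F1. Brief hydrolysis with aqueous HCl in THF unmasks 6, and treatment with K2CO3 in DMF closes ring C, so the route is rejoined at 7.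

Step 8. The sequence may stall after the conjugate reduction. Racemisation of 11 may be too slow relative to its reduction, which would erode selectivity. The C7 silyl ether may be lost in the formate medium, and the electron-rich benzylic alcohol may ionise. The fallback sets out from 10 and sets C3 by enantioselective protonation instead of by reduction. 1,4-Reduction with lithium tri-sec-butylborohydride (THF, −78 °C) and trapping of the enolate with allyl chloroformate should give the allyl enol carbonate F2. Decarboxylative asymmetric protonation follows, using Pd2(dba)3, the enantiomer of the t-Bu-PHOX ligand that leads to the S ketone, Meldrum's acid as proton source, and dioxane. This should deliver the ketone under neutral conditions, so the route is rejoined at 13 and steps 8 and 9 are bypassed.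

Step 7. Transfer of the allylic unit through its γ-carbon (reverse-prenyl isomers), an incomplete second coupling next to the bulky silyl ethers, and protodebromination are the likely problems. The fallback sets out from 9 and separates C–C coupling from installation of the gem-dimethyl end. Two-fold Stille allylation with allyltributylstannane (Pd(PPh3)4, toluene), which has no regiochemical ambiguity, should give the diallyl isoflavone F3. Two-fold cross-metathesis with excess 2-methylbut-2-ene (second-generation Grubbs catalyst, CH2Cl2, 40 °C) then rejoins the route at 10.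

**Further compounds**
F1 | step 4 | 2-(3-bromo-4-methoxyphenyl)-1-(5-bromo-2-fluoro-4-methoxyphenyl)-3,3-dimethoxypropan-1-one (racemic) | COC(OC)C(c1ccc(OC)c(Br)c1)C(=O)c1cc(Br)c(OC)cc1F
F2 | step 8 | allyl {7-(tert-butyldimethylsilyloxy)-3-[4-(tert-butyldimethylsilyloxy)-3-(3-methylbut-2-enyl)phenyl]-6-(3-methylbut-2-enyl)-2H-chromen-4-yl} carbonate | C=CCOC(=O)OC1=C(c2ccc(O[Si](C)(C)C(C)(C)C)c(CC=C(C)C)c2)COc2cc(O[Si](C)(C)C(C)(C)C)c(CC=C(C)C)cc12
F3 | step 7 | 6-allyl-3-[3-allyl-4-(tert-butyldimethylsilyloxy)phenyl]-7-(tert-butyldimethylsilyloxy)-4H-chromen-4-one | C=CCc1cc(-c2coc3cc(O[Si](C)(C)C(C)(C)C)c(CC=C)cc3c2=O)ccc1O[Si](C)(C)C(C)(C)C
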